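**Plan**
- Retrosynthesis cuts first the three Cβ–C(aryl) bonds of the caffeoyl arms (threefold Heck arylation), then the three acrylate ester C–O bonds at O1, O3 and O5, then the succinate ester C–O bond at O4, leaving (−)-quinic acid.
- Enabling feature: O1 (on the quaternary C1 that also bears CO2H), O3 and O5 of the cyclohexane each carry a propenoate whose β-carbon is bonded to a catechol ring, so each arm can be grown from a small acrylate ester. O4 carries the succinate and takes no part.
- Forward order: carboxyl capped as the 4-methoxybenzyl ester, O3/O5 silylated, O4 succinylated, silyl ethers removed, O1/O3/O5 acryloylated, three ketal-protected catechol rings attached, all acid-labile groups removed in one operation.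
- Stereochemistry: the four ring stereocentres come unchanged from (−)-quinic acid, since no step breaks a bond at C1, C3, C4 or C5. The three E alkenes arise from syn insertion and syn β-hydride elimination in the arylation.
- No ring of the target is built; the chain is joined only at the three acrylate termini.

Key step: step 7

Remark: quinate locants are those of the parent acid (C1 bears CO2R and O1; O3 is cis to O4; O5 is trans to O4), and the configuration of (−)-quinic acid is kept at all four ring carbons in every intermediate.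
Remark: 4-tert-butoxy-4-oxobutanoic acid (mono-tert-butyl succinate) is taken as a purchased material.
Remark: in steps 5 and 7 the same building block is consumed three times per molecule of substrate. The singly and doubly converted species are numbered as non-isolated intermediates and drawn as the positional isomers assumed to form first (equatorial O5 arm, then axial O3 arm, then tertiary O1 arm); any other order converges on the same product. In steps 2 and 8 the partly silylated and partly deketalised species are treated as stages of one reaction.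

**Step 1**
Reactants: 1 (−)-quinic acid
Product: 2 4-methoxybenzyl quinate
Conditions: Cs2CO3 (0.55 equiv), 4-methoxybenzyl chloride (1.1 equiv), Bu4NI (cat.), DMF, rt
Reagents that add atoms: 4-methoxybenzyl chloride, COc1ccc(CCl)cc1
Why: Carboxylate O-alkylation (SN2 esterification of the caesium salt) should be clean because the carboxylate is far more nucleophilic than the four neutral hydroxyls, as in the analogous benzylation of quinic acid, and no stereocentre is involved.

**Step 2**
Reactants: 2 4-methoxybenzyl quinate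
Product: 3 4-methoxybenzyl 3,5-bis-O-(tert-butyldimethylsilyl)quinate
Conditions: TBSCl (2.3 equiv), Et3N, DMAP (cat.), DMF, 0 °C to rt
Reagents that add atoms: tert-butyldimethylsilyl chloride, CC(C)(C)[Si](C)(C)Cl
Why: Regioselective silyl ether formation, in which the bulky silyl chloride should take the secondary hydroxyls O3 and O5 and leave the doubly flanked O4 and the tertiary O1 free, the pattern established for simple alkyl quinates.

**Step 3**
Reactants: 3 4-methoxybenzyl 3,5-bis-O-(tert-butyldimethylsilyl)quinate; 4 4-tert-butoxy-4-oxobutanoic acid (1.5 equiv)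
Product: 5 4-methoxybenzyl 4-O-(4-tert-butoxy-4-oxobutanoyl)-3,5-bis-O-(tert-butyldimethylsilyl)quinate
Conditions: EDC·HCl, DMAP, CH2Cl2, 0 °C to rt
Reagents that add atoms: none
Why: Steglich esterification, in which the acylpyridinium derived from the carbodiimide-activated half-ester should acylate the only free secondary hydroxyl (O4) while the tertiary O1 next to the ester is too hindered to compete at room temperature.

**Step 4**
Reactants: 5 4-methoxybenzyl 4-O-(4-tert-butoxy-4-oxobutanoyl)-3,5-bis-O-(tert-butyldimethylsilyl)quinate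
Product: 6 4-methoxybenzyl 4-O-(4-tert-butoxy-4-oxobutanoyl)quinate
Conditions: HF·pyridine, pyridine, THF, 0 °C to rt
Reagents that add atoms: none
Why: Fluoride-mediated silyl ether cleavage in a buffered acidic medium, chosen because acid suppresses migration of the O4 succinate to the freed O3 and O5 hydroxyls and leaves both the tert-butyl and the 4-methoxybenzyl ester intact.

**Step 5**
Reactants: 6 4-methoxybenzyl 4-O-(4-tert-butoxy-4-oxobutanoyl)quinate; 7 acryloyl chloride (three equivalents are incorporated, 6 equiv charged)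
Product: 10 4-methoxybenzyl 1,3,5-tri-O-acryloyl-4-O-(4-tert-butoxy-4-oxobutanoyl)quinate, via 5-O-monoacrylate 8 (not isolated), via 3,5-bis-acrylate 9 (not isolated)
Conditions: i-Pr2NEt (7 equiv), DMAP (cat.), BHT (trace), CH2Cl2, −20 °C to rt
Reagents that add atoms: acryloyl chloride (second and third equivalents of 7), C=CC(=O)Cl
Why: Exhaustive O-acylation with an acid chloride under nucleophilic catalysis, each acylation consuming one molecule of 7 in the expected order equatorial O5, axial O3, tertiary O1, where the small acryloyl group should reach even O1 (whose acylation in quinate esters is known for acetyl and aroyl chlorides) and fast acylation at low temperature should outrun base-induced succinate migration.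

**Step 6**
Reactants: 11 4-bromocatechol
Product: 12 5-bromo-2,2-dimethyl-1,3-benzodioxole
Conditions: 2,2-dimethoxypropane, TsOH·H2O (cat.), toluene, reflux, Soxhlet thimble of 4 Å molecular sieves
Reagents that add atoms: 2,2-dimethoxypropane, COC(C)(C)OC
Why: Acid-catalysed transketalisation, in which the two ortho phenolic oxygens close the five-membered cyclic ketal once methanol is removed continuously.

**Step 7**
Reactants: 10 4-methoxybenzyl 1,3,5-tri-O-acryloyl-4-O-(4-tert-butoxy-4-oxobutanoyl)quinate; 12 5-bromo-2,2-dimethyl-1,3-benzodioxole (three equivalents are incorporated, 3.6 equiv charged)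
Product: 15 4-methoxybenzyl 4-O-(4-tert-butoxy-4-oxobutanoyl)-1,3,5-tris-O-[(E)-3-(2,2-dimethyl-1,3-benzodioxol-5-yl)prop-2-enoyl]quinate, via mono-arylated bis-acrylate 13 (not isolated), via bis-arylated mono-acrylate 14 (not isolated)
Conditions: Pd(P(t-Bu)3)2 (6 mol%), Cy2NMe (4.5 equiv), BHT (trace), 1,4-dioxane, rt to 50 °C
Reagents that add atoms: 5-bromo-2,2-dimethyl-1,3-benzodioxole (second and third equivalents of 12), CC1(C)Oc2ccc(Br)cc2O1
Why: Mizoroki–Heck reaction in which the aryl bromide adds oxidatively to monoligated zerovalent palladium, the acrylate C=C inserts syn into the Pd–aryl bond with the aryl group going to the unsubstituted β-carbon, and syn β-hydride elimination releases the E-cinnamate while the amine returns the palladium hydride to the zerovalent state; the cycle then runs again on 13 and on 14, one molecule of 12 being consumed per acrylate. The closest known reaction type is the arylation of acrylate esters with electron-rich aryl bromides by palladium with P(t-Bu)3 and a hindered tertiary amine at or near room temperature. No ring is closed and no stereocentre is formed or touched, the four quinate stereocentres being spectators. The step needs β-regioselectivity, E geometry and a single arylation per terminus: the first two follow from the polarised monosubstituted acrylate and the preference for the rotamer with aryl and ester anti in β-hydride elimination, the third from the much slower insertion of the resulting β-substituted cinnamate. Because every oxygen of the core is already acylated and the catechols are ketalised, the amine base cannot trigger acyl migration, and the mild temperature together with a radical inhibitor should keep the tris-acrylate from cross-linking.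

**Step 8**
Reactants: 15 4-methoxybenzyl 4-O-(4-tert-butoxy-4-oxobutanoyl)-1,3,5-tris-O-[(E)-3-(2,2-dimethyl-1,3-benzodioxol-5-yl)prop-2-enoyl]quinate
Product: 17 1,3,5-tri-O-caffeoyl-4-O-succinylquinic acid (CNP0143991.1), via tris-acetonide diacid 16 (not isolated)
Conditions: TFA/CH2Cl2 (1:1), anisole (10 equiv), 0 °C to rt; then H2O (to 10% v/v), rt, under argon
Reagents that add atoms: none
Why: Global acidolysis in two stages in one flask, in which the 4-methoxybenzyl ester ionises to a benzylic cation that anisole traps by Friedel–Crafts alkylation and the tert-butyl ester loses 2-methylpropene by an E1 path while the catechols should still be largely masked, after which added water hydrolyses the three aryl ketals through oxocarbenium ions, the secondary alkyl esters being inert to trifluoroacetic acid at room temperature and no stereocentre being touched.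

**Compound list**
1 | (−)-quinic acid | O[C@H]1[C@H](O)C[C@](O)(C(=O)O)C[C@H]1O | starting material
2 | 4-methoxybenzyl quinate | O[C@H]1[C@H](O)C[C@](O)(C(=O)OCc2ccc(OC)cc2)C[C@H]1O | intermediate
3 | 4-methoxybenzyl 3,5-bis-O-(tert-butyldimethylsilyl)quinate (O1 and O4 free) | O[C@H]1[C@H](O[Si](C)(C)C(C)(C)C)C[C@](O)(C(=O)OCc2ccc(OC)cc2)C[C@H]1O[Si](C)(C)C(C)(C)C | intermediate
4 | 4-tert-butoxy-4-oxobutanoic acid (mono-tert-butyl succinate) | CC(C)(C)OC(=O)CCC(=O)O | starting material
5 | 4-methoxybenzyl 4-O-(4-tert-butoxy-4-oxobutanoyl)-3,5-bis-O-(tert-butyldimethylsilyl)quinate | CC(C)(C)OC(=O)CCC(=O)O[C@H]1[C@H](O[Si](C)(C)C(C)(C)C)C[C@](O)(C(=O)OCc2ccc(OC)cc2)C[C@H]1O[Si](C)(C)C(C)(C)C | intermediate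
6 | 4-methoxybenzyl 4-O-(4-tert-butoxy-4-oxobutanoyl)quinate (O1, O3, O5 free) | CC(C)(C)OC(=O)CCC(=O)O[C@H]1[C@H](O)C[C@](O)(C(=O)OCc2ccc(OC)cc2)C[C@H]1O | intermediate
7 | acryloyl chloride | C=CC(=O)Cl | starting material
8 | 4-methoxybenzyl 5-O-acryloyl-4-O-(4-tert-butoxy-4-oxobutanoyl)quinate (O1 and O3 free, not isolated) | CC(C)(C)OC(=O)CCC(=O)O[C@H]1[C@H](OC(=O)C=C)C[C@](O)(C(=O)OCc2ccc(OC)cc2)C[C@H]1O | intermediate
9 | 4-methoxybenzyl 3,5-di-O-acryloyl-4-O-(4-tert-butoxy-4-oxobutanoyl)quinate (O1 free, not isolated) | CC(C)(C)OC(=O)CCC(=O)O[C@H]1[C@H](OC(=O)C=C)C[C@](O)(C(=O)OCc2ccc(OC)cc2)C[C@H]1OC(=O)C=C | intermediate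
10 | 4-methoxybenzyl 1,3,5-tri-O-acryloyl-4-O-(4-tert-butoxy-4-oxobutanoyl)quinate | CC(C)(C)OC(=O)CCC(=O)O[C@H]1[C@H](OC(=O)C=C)C[C@](OC(=O)C=C)(C(=O)OCc2ccc(OC)cc2)C[C@H]1OC(=O)C=C | intermediate
11 | 4-bromocatechol | Oc1ccc(Br)cc1O | starting material
12 | 5-bromo-2,2-dimethyl-1,3-benzodioxole | CC1(C)Oc2ccc(Br)cc2O1 | intermediate
13 | 4-methoxybenzyl 1,3-di-O-acryloyl-4-O-(4-tert-butoxy-4-oxobutanoyl)-5-O-[(E)-3-(2,2-dimethyl-1,3-benzodioxol-5-yl)prop-2-enoyl]quinate (mono-arylated, not isolated) | CC(C)(C)OC(=O)CCC(=O)O[C@H]1[C@H](OC(=O)/C=C/c2ccc3OC(C)(C)Oc3c2)C[C@](OC(=O)C=C)(C(=O)OCc2ccc(OC)cc2)C[C@H]1OC(=O)C=C | intermediate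
14 | 4-methoxybenzyl 1-O-acryloyl-4-O-(4-tert-butoxy-4-oxobutanoyl)-3,5-bis-O-[(E)-3-(2,2-dimethyl-1,3-benzodioxol-5-yl)prop-2-enoyl]quinate (bis-arylated, not isolated) | CC(C)(C)OC(=O)CCC(=O)O[C@H]1[C@H](OC(=O)/C=C/c2ccc3OC(C)(C)Oc3c2)C[C@](OC(=O)C=C)(C(=O)OCc2ccc(OC)cc2)C[C@H]1OC(=O)/C=C/c1ccc2OC(C)(C)Oc2c1 | intermediate
15 | 4-methoxybenzyl 4-O-(4-tert-butoxy-4-oxobutanoyl)-1,3,5-tris-O-[(E)-3-(2,2-dimethyl-1,3-benzodioxol-5-yl)prop-2-enoyl]quinate | CC(C)(C)OC(=O)CCC(=O)O[C@H]1[C@H](OC(=O)/C=C/c2ccc3OC(C)(C)Oc3c2)C[C@](OC(=O)/C=C/c2ccc3OC(C)(C)Oc3c2)(C(=O)OCc2ccc(OC)cc2)C[C@H]1OC(=O)/C=C/c1ccc2OC(C)(C)Oc2c1 | intermediate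
16 | 4-O-(3-carboxypropanoyl)-1,3,5-tris-O-[(E)-3-(2,2-dimethyl-1,3-benzodioxol-5-yl)prop-2-enoyl]quinic acid (tris-acetonide diacid, not isolated) | O=C(O)CCC(=O)O[C@H]1[C@H](OC(=O)/C=C/c2ccc3OC(C)(C)Oc3c2)C[C@](OC(=O)/C=C/c2ccc3OC(C)(C)Oc3c2)(C(=O)O)C[C@H]1OC(=O)/C=C/c1ccc2OC(C)(C)Oc2c1 | intermediate
17 | 1,3,5-tri-O-[(E)-caffeoyl]-4-O-succinylquinic acid (CNP0143991.1) | O=C(O)CCC(=O)O[C@H]1[C@H](OC(=O)/C=C/c2ccc(O)c(O)c2)C[C@](OC(=O)/C=C/c2ccc(O)c(O)c2)(C(=O)O)C[C@H]1OC(=O)/C=C/c1ccc(O)c(O)c1 | target

**Step count**
Total: 8 steps. Longest linear sequence: 7 steps (steps 1, 2, 3, 4, 5, 7, 8 from (−)-quinic acid); step 6 is a one-step side branch.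

**Steps most likely to fail**

Step 7 (threefold arylation). The catalyst may die before the second or third acrylate has reacted on the increasingly crowded substrate, and the tris-acrylate may cross-link by radical polymerisation, leaving partly arylated mixtures that are hard to separate. The fallback makes the Cβ–aryl bond on a simple acrylate and then acylates the core. It sets out from 12 and 6 and comes back at 15. Heck coupling of 12 with acrylic acid (Pd(OAc)2, P(o-tol)3, Et3N, MeCN, 90 °C) should give (E)-3-(2,2-dimethyl-1,3-benzodioxol-5-yl)prop-2-enoic acid F1. 1-Chloro-N,N,2-trimethylprop-1-en-1-amine in CH2Cl2 at rt converts it under neutral conditions, which spare the ketal, into (E)-3-(2,2-dimethyl-1,3-benzodioxol-5-yl)prop-2-enoyl chloride F2. Threefold acylation of triol 6 with this chloride (pyridine, DMAP, CH2Cl2, rt to 40 °C), a well-known way of esterifying all quinate hydroxyls including O1, then gives 15.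

Step 5 (tris-acryloylation). Acylation may stop short at the crowded tertiary O1, the amine may start oligomerisation of the acryloyl units, and the succinate may shift from O4 to O3 or O5 before its neighbours are capped. The fallback uses a saturated, masked acrylate. It sets out from 6 and comes back at 10. Acylation with 3-chloropropanoyl chloride (pyridine, DMAP, CH2Cl2, 0 to 40 °C), which cannot polymerise and can be pushed thermally, should give 4-methoxybenzyl 4-O-(4-tert-butoxy-4-oxobutanoyl)-1,3,5-tris-O-(3-chloropropanoyl)quinate F3. Threefold E1cB dehydrochlorination with Et3N in MeCN at rt to 40 °C then unveils the tris-acrylate 10.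

Step 8 (global acidolysis). The 4-methoxybenzyl or tert-butyl cations may alkylate the electron-rich rings once the catechols are free, the ketals on the acceptor-substituted rings may hydrolyse slowly, and prolonged aqueous acid may start to cleave esters. The fallback changes the phenol protection to silyl ethers that fall to fluoride as the last event, after the cation-forming acidolysis is over. It sets out from 11 and 10 and comes back at 17. Silylation of 11 (TBSCl, imidazole, DMF) gives 4-bromo-1,2-bis(tert-butyldimethylsilyloxy)benzene F4. Its threefold Heck coupling with 10 under the conditions of step 7 should give 4-methoxybenzyl 4-O-(4-tert-butoxy-4-oxobutanoyl)-1,3,5-tris-O-[(E)-3-[3,4-bis(tert-butyldimethylsilyloxy)phenyl]prop-2-enoyl]quinate F5. Anhydrous TFA/CH2Cl2 with anisole at 0 °C removes both carboxyl esters while the phenols stay capped, giving 4-O-(3-carboxypropanoyl)-1,3,5-tris-O-[(E)-3-[3,4-bis(tert-butyldimethylsilyloxy)phenyl]prop-2-enoyl]quinic acid F6. HF·pyridine in pyridine/THF then cleaves the six aryl silyl ethers to give 17.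

**Further compounds**
F1 | step 7 | (E)-3-(2,2-dimethyl-1,3-benzodioxol-5-yl)prop-2-enoic acid | OC(=O)/C=C/c1ccc2OC(C)(C)Oc2c1
F2 | step 7 | (E)-3-(2,2-dimethyl-1,3-benzodioxol-5-yl)prop-2-enoyl chloride | ClC(=O)/C=C/c1ccc2OC(C)(C)Oc2c1
F3 | step 5 | 4-methoxybenzyl 4-O-(4-tert-butoxy-4-oxobutanoyl)-1,3,5-tris-O-(3-chloropropanoyl)quinate | CC(C)(C)OC(=O)CCC(=O)O[C@H]1[C@H](OC(=O)CCCl)C[C@](OC(=O)CCCl)(C(=O)OCc2ccc(OC)cc2)C[C@H]1OC(=O)CCCl
F4 | step 8 | 4-bromo-1,2-bis(tert-butyldimethylsilyloxy)benzene | CC(C)(C)[Si](C)(C)Oc1ccc(Br)cc1O[Si](C)(C)C(C)(C)C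
F5 | step 8 | 4-methoxybenzyl 4-O-(4-tert-butoxy-4-oxobutanoyl)-1,3,5-tris-O-[(E)-3-[3,4-bis(tert-butyldimethylsilyloxy)phenyl]prop-2-enoyl]quinate | CC(C)(C)OC(=O)CCC(=O)O[C@H]1[C@H](OC(=O)/C=C/c2ccc(O[Si](C)(C)C(C)(C)C)c(O[Si](C)(C)C(C)(C)C)c2)C[C@](OC(=O)/C=C/c2ccc(O[Si](C)(C)C(C)(C)C)c(O[Si](C)(C)C(C)(C)C)c2)(C(=O)OCc2ccc(OC)cc2)C[C@H]1OC(=O)/C=C/c1ccc(O[Si](C)(C)C(C)(C)C)c(O[Si](C)(C)C(C)(C)C)c1
F6 | step 8 | 4-O-(3-carboxypropanoyl)-1,3,5-tris-O-[(E)-3-[3,4-bis(tert-butyldimethylsilyloxy)phenyl]prop-2-enoyl]quinic acid | O=C(O)CCC(=O)O[C@H]1[C@H](OC(=O)/C=C/c2ccc(O[Si](C)(C)C(C)(C)C)c(O[Si](C)(C)C(C)(C)C)c2)C[C@](OC(=O)/C=C/c2ccc(O[Si](C)(C)C(C)(C)C)c(O[Si](C)(C)C(C)(C)C)c2)(C(=O)O)C[C@H]1OC(=O)/C=C/c1ccc(O[Si](C)(C)C(C)(C)C)c(O[Si](C)(C)C(C)(C)C)c1
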